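Indole B carries only hydrogen at C2 and is joined to ring C (the tetramethoxybenzene) through C3. Its C2–C3 unit is therefore traced back to an alkyne on ring C, with a removable silyl group on the carbon that becomes C2. A Larock heteroannulation with 5-bromo-2-iodoaniline creates the C3a–C3 and C2–N1 bonds, and with them the five-membered ring of indole B, in a single operation. It also leaves a bromide at C6 as the handle for the prenyl group. The precursor is a para-disubstituted tetramethoxybenzene bearing a trimethylsilylethynyl group and the doubly TIPS-protected 5-hydroxyindol-3-yl unit (indole A). It is assembled by two successive cross-couplings on the symmetric dibromide.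

Key step: step 6

Remark: the target has no stereocentre and no configurationally relevant double bond. The two ring C–indole axes are taken as freely rotating, so no stereochemical element has to be set.

Step 1
Reactants: 1 1,2,4,5-tetramethoxybenzene
Product: 2 1,4-dibromo-2,3,5,6-tetramethoxybenzene
Conditions: Br2 (2.2 equiv), CH2Cl2, 0 °C → rt
Reagents that add atoms: bromine, BrBr
Why: Electrophilic aromatic bromination, in which the only two free ring positions are para to each other and each is activated by flanking methoxy groups, so exhaustive bromination can give only the para-dibromide.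

Step 2
Reactants: 3 5-hydroxyindole
Product: 4 1-(triisopropylsilyl)-5-(triisopropylsilyloxy)indole
Conditions: NaH (2.5 equiv), TIPSCl (2.3 equiv), THF, 0 °C → rt
Reagents that add atoms: triisopropylsilyl chloride (TIPSCl), CC(C)[Si](Cl)(C(C)C)C(C)C
Why: Double silylation of the deprotonated phenol and indole nitrogen, which masks both acidic sites against the later palladium chemistry and places a bulky group on N1 that shields C2 and C7.

Step 3
Reactants: 4 1-(triisopropylsilyl)-5-(triisopropylsilyloxy)indole
Product: 5 3-(4,4,5,5-tetramethyl-1,3,2-dioxaborolan-2-yl)-1-(triisopropylsilyl)-5-(triisopropylsilyloxy)indole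
Conditions: [Ir(OMe)(cod)]2 (2 mol %), dtbpy (4 mol %), B2pin2 (1.1 equiv), THF, 60 °C
Reagents that add atoms: bis(pinacolato)diboron, CC1(C)OB(B2OC(C)(C)C(C)(C)O2)OC1(C)C
Why: Sterically governed iridium-catalysed aromatic C–H borylation, in which N-TIPS blocks C2 and C7 and O-TIPS blocks C4 and C6, leaving C3, the established site for N-silylindoles.

Step 4
Reactants: 2 1,4-dibromo-2,3,5,6-tetramethoxybenzene; 5 3-(4,4,5,5-tetramethyl-1,3,2-dioxaborolan-2-yl)-1-(triisopropylsilyl)-5-(triisopropylsilyloxy)indole
Product: 6 3-(4-bromo-2,3,5,6-tetramethoxyphenyl)-1-(triisopropylsilyl)-5-(triisopropylsilyloxy)indole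
Conditions: 2 (3 equiv), Pd(PPh3)4 (5 mol %), Na2CO3 (2 M aq), DME, 85 °C
Reagents that add atoms: none
Why: Suzuki–Miyaura coupling in which a threefold excess of the cheap, recoverable symmetric dibromide favours single substitution, and a triphenylphosphine catalyst is chosen because it does not tend to stay on the arene and attack the second C–Br bond.

Step 5
Reactants: 6 3-(4-bromo-2,3,5,6-tetramethoxyphenyl)-1-(triisopropylsilyl)-5-(triisopropylsilyloxy)indole; 7 trimethylsilylacetylene
Product: 8 3-[2,3,5,6-tetramethoxy-4-(trimethylsilylethynyl)phenyl]-1-(triisopropylsilyl)-5-(triisopropylsilyloxy)indole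
Conditions: PdCl2(PhCN)2 (5 mol %), [HP(t-Bu)3]BF4 (10 mol %), CuI (5 mol %), i-Pr2NH, dioxane, 60 °C, sealed tube
Reagents that add atoms: none
Why: Sonogashira coupling in which the bulky, electron-rich P(t-Bu)3 ligand allows oxidative addition to the electron-rich, doubly ortho-substituted C–Br bond at moderate temperature, while the amine base leaves all Si–O, Si–N and Si–C bonds intact.

Step 6
Reactants: 8 3-[2,3,5,6-tetramethoxy-4-(trimethylsilylethynyl)phenyl]-1-(triisopropylsilyl)-5-(triisopropylsilyloxy)indole; 9 5-bromo-2-iodoaniline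
Product: 10 6-bromo-3-{2,3,5,6-tetramethoxy-4-[1-(triisopropylsilyl)-5-(triisopropylsilyloxy)indol-3-yl]phenyl}-2-(trimethylsilyl)-1H-indole
Conditions: 9 (1.5 equiv), Pd(OAc)2 (10 mol %), LiCl (1 equiv), Na2CO3 (3 equiv), dry DMF, 100 °C, argon
Reagents that add atoms: none
Why: Zerovalent palladium formed in the flask from Pd(OAc)2 inserts into the weak C–I bond of 9, alkyne 8 coordinates and undergoes syn carbopalladation, the amino group then binds to divalent palladium with transfer of HI to the carbonate, and C–N reductive elimination releases 10 and regenerates the catalyst. The closest known reaction type is the Larock indole synthesis of 2-iodoanilines with 1-aryl-2-silylalkynes, which gives 3-aryl-2-silylindoles. The pyrrole ring of indole B closes as a formal [3+2] heteroannulation (N1, C7a and C3a from 9, C2 and C3 from 8), and the ring-closing event is reductive elimination from a six-membered azapalladacycle. No stereocentre is created. The insertion must join the aryl carbon of 9 to the alkyne carbon attached to ring C, and the trimethylsilyl group secures this because silicon strongly prefers the carbon next to the long C–Pd bond over the carbon of the short forming C–C bond, so it ends at C2. The step must also distinguish the two halogens of 9, and under phosphine-free conditions oxidative addition to C–I is far faster than to C–Br, so the bromide para to the iodine-bearing carbon is retained and becomes C6.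

Step 7
Reactants: 10 6-bromo-3-{2,3,5,6-tetramethoxy-4-[1-(triisopropylsilyl)-5-(triisopropylsilyloxy)indol-3-yl]phenyl}-2-(trimethylsilyl)-1H-indole; 11 tributyl(3-methylbut-2-enyl)stannane
Product: 12 6-(3-methylbut-2-enyl)-3-{2,3,5,6-tetramethoxy-4-[1-(triisopropylsilyl)-5-(triisopropylsilyloxy)indol-3-yl]phenyl}-2-(trimethylsilyl)-1H-indole
Conditions: 11 (1.5 equiv), Pd(PPh3)4 (10 mol %), degassed DMF, 100 °C
Reagents that add atoms: none
Why: Stille coupling under neutral conditions that tolerates the free N–H and every silyl group, with the aryl(prenyl)palladium intermediate expected to eliminate reductively at the unsubstituted allyl terminus and so give the linear prenyl arene.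

Step 8
Reactants: 12 6-(3-methylbut-2-enyl)-3-{2,3,5,6-tetramethoxy-4-[1-(triisopropylsilyl)-5-(triisopropylsilyloxy)indol-3-yl]phenyl}-2-(trimethylsilyl)-1H-indole
Product: 13 3-{4-[6-(3-methylbut-2-enyl)-1H-indol-3-yl]-2,3,5,6-tetramethoxyphenyl}-1H-indol-5-ol (target)
Conditions: TBAF (1 M in THF, 6 equiv), THF, rt → 60 °C, argon
Reagents that add atoms: none
Why: Fluoride-induced global desilylation, in which Si–F bond formation cleaves the O–Si and N–Si bonds at once and, on warming, the C2–Si bond of indole B (protodesilylation by the water in the reagent), while the prenyl alkene and the methyl ethers are inert to fluoride.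

Compound list
1 | 1,2,4,5-tetramethoxybenzene | COc1cc(OC)c(OC)cc1OC | starting material
2 | 1,4-dibromo-2,3,5,6-tetramethoxybenzene | COc1c(Br)c(OC)c(OC)c(Br)c1OC | intermediate
3 | 5-hydroxyindole | Oc1ccc2[nH]ccc2c1 | starting material
4 | 1-(triisopropylsilyl)-5-(triisopropylsilyloxy)indole | CC(C)[Si](C(C)C)(C(C)C)Oc1ccc2c(ccn2[Si](C(C)C)(C(C)C)C(C)C)c1 | intermediate
5 | 3-(4,4,5,5-tetramethyl-1,3,2-dioxaborolan-2-yl)-1-(triisopropylsilyl)-5-(triisopropylsilyloxy)indole | CC(C)[Si](C(C)C)(C(C)C)Oc1ccc2c(c1)c(B1OC(C)(C)C(C)(C)O1)cn2[Si](C(C)C)(C(C)C)C(C)C | intermediate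
6 | 3-(4-bromo-2,3,5,6-tetramethoxyphenyl)-1-(triisopropylsilyl)-5-(triisopropylsilyloxy)indole | COc1c(Br)c(OC)c(OC)c(-c2cn([Si](C(C)C)(C(C)C)C(C)C)c3ccc(O[Si](C(C)C)(C(C)C)C(C)C)cc23)c1OC | intermediate
7 | trimethylsilylacetylene | C#C[Si](C)(C)C | starting material
8 | 3-[2,3,5,6-tetramethoxy-4-(trimethylsilylethynyl)phenyl]-1-(triisopropylsilyl)-5-(triisopropylsilyloxy)indole | C[Si](C)(C)C#Cc1c(OC)c(OC)c(-c2cn([Si](C(C)C)(C(C)C)C(C)C)c3ccc(O[Si](C(C)C)(C(C)C)C(C)C)cc23)c(OC)c1OC | intermediate
9 | 5-bromo-2-iodoaniline | Nc1cc(Br)ccc1I | starting material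
10 | 6-bromo-3-{2,3,5,6-tetramethoxy-4-[1-(triisopropylsilyl)-5-(triisopropylsilyloxy)indol-3-yl]phenyl}-2-(trimethylsilyl)-1H-indole | COc1c(OC)c(-c2cn([Si](C(C)C)(C(C)C)C(C)C)c3ccc(O[Si](C(C)C)(C(C)C)C(C)C)cc23)c(OC)c(OC)c1-c1c([Si](C)(C)C)[nH]c2cc(Br)ccc12 | intermediate
11 | tributyl(3-methylbut-2-enyl)stannane | CCCC[Sn](CCCC)(CCCC)CC=C(C)C | starting material
12 | 6-(3-methylbut-2-enyl)-3-{2,3,5,6-tetramethoxy-4-[1-(triisopropylsilyl)-5-(triisopropylsilyloxy)indol-3-yl]phenyl}-2-(trimethylsilyl)-1H-indole | COc1c(OC)c(-c2cn([Si](C(C)C)(C(C)C)C(C)C)c3ccc(O[Si](C(C)C)(C(C)C)C(C)C)cc23)c(OC)c(OC)c1-c1c([Si](C)(C)C)[nH]c2cc(CC=C(C)C)ccc12 | intermediate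
13 | 3-{4-[6-(3-methylbut-2-enyl)-1H-indol-3-yl]-2,3,5,6-tetramethoxyphenyl}-1H-indol-5-ol | COc1c(OC)c(-c2c[nH]c3ccc(O)cc23)c(OC)c(OC)c1-c1c[nH]c2cc(CC=C(C)C)ccc12 | target

Total step count: 8
Longest linear sequence: 7 steps (steps 2 to 8, from 5-hydroxyindole 3)

Steps most likely to fail

Step 6.
- **What may go wrong:** Both alkyne substituents are bulky, so insertion may be slow or may lose its orientation. The carbonate may strip the alkynyl silicon before insertion. Prolonged heating may bring the C–Br bond into play.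
- **Fallback:** The annulation is given up and a preformed indole B is attached by a second Suzuki–Miyaura coupling, setting out from bromide 6. Commercial 6-bromoindole (Brc1ccc2cc[nH]c2c1) is N-silylated (NaH, TIPSCl, THF) to 6-bromo-1-(triisopropylsilyl)indole F1. F1 is coupled with stannane 11 (Pd(PPh3)4, DMF) to 6-(3-methylbut-2-enyl)-1-(triisopropylsilyl)indole F2. F2 is borylated at C3 ([Ir(OMe)(cod)]2, dtbpy, B2pin2) to 6-(3-methylbut-2-enyl)-3-(4,4,5,5-tetramethyl-1,3,2-dioxaborolan-2-yl)-1-(triisopropylsilyl)indole F3. F3 and 6 are joined (Pd(PPh3)4, aq Na2CO3, DME) to the tris-TIPS bis-indolyl tetramethoxybenzene F4. TBAF in THF takes F4 back to the route at target 13.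

Step 4.
- **What may go wrong:** A second coupling may occur on the product bromide. The indol-3-yl boronate may protodeboronate faster than it transmetalates to the hindered arylpalladium species. The phenolic silyl ether may erode in the hot aqueous base.
- **Fallback:** The polarity is reversed and the coupling is run base-free as a Negishi reaction, setting out from 2 and 4. Compound 4 is iodinated at C3 (NIS, THF, 0 °C) to 3-iodo-1-(triisopropylsilyl)-5-(triisopropylsilyloxy)indole F5. Dibromide 2 undergoes a single bromine–lithium exchange, fixed by stoichiometry (n-BuLi, 1.0 equiv, THF, −78 °C), to (4-bromo-2,3,5,6-tetramethoxyphenyl)lithium F6. F6 is transmetalated with ZnCl2 to (4-bromo-2,3,5,6-tetramethoxyphenyl)zinc chloride F7. Pd(PPh3)4 in THF at 50 °C couples F7 with the more reactive C–I bond of F5, and the sequence returns to the route at 6.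

Step 7.
- **What may go wrong:** Allylic transposition during transfer of the prenyl group may attach the tertiary carbon. The double bond may migrate into conjugation with the ring. The bromide may be reduced.
- **Fallback:** The prenyl group is built in two stages from an allyl group, which has no regiochemical ambiguity, setting out from 10. Stille coupling with allyltributylstannane (Pd(PPh3)4, DMF, 90 °C) gives the 6-allyl analogue of 12, 6-allyl-3-{2,3,5,6-tetramethoxy-4-[1-(triisopropylsilyl)-5-(triisopropylsilyloxy)indol-3-yl]phenyl}-2-(trimethylsilyl)-1H-indole F8. Cross-metathesis with excess 2-methyl-2-butene (second-generation Grubbs catalyst, CH2Cl2, 40 °C) converts the terminal alkene into the trisubstituted one and returns to the route at 12.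

Further compounds
F1 | step 6 | 6-bromo-1-(triisopropylsilyl)indole | CC(C)[Si](C(C)C)(C(C)C)n1ccc2ccc(Br)cc21
F2 | step 6 | 6-(3-methylbut-2-enyl)-1-(triisopropylsilyl)indole | CC(C)=CCc1ccc2ccn([Si](C(C)C)(C(C)C)C(C)C)c2c1
F3 | step 6 | 6-(3-methylbut-2-enyl)-3-(4,4,5,5-tetramethyl-1,3,2-dioxaborolan-2-yl)-1-(triisopropylsilyl)indole | CC(C)=CCc1ccc2c(B3OC(C)(C)C(C)(C)O3)cn([Si](C(C)C)(C(C)C)C(C)C)c2c1
F4 | step 6 | tris-TIPS bis-indolyl tetramethoxybenzene (N-TIPS, O-TIPS on indole A; N-TIPS, 6-prenyl on indole B) | COc1c(OC)c(-c2cn([Si](C(C)C)(C(C)C)C(C)C)c3ccc(O[Si](C(C)C)(C(C)C)C(C)C)cc23)c(OC)c(OC)c1-c1cn([Si](C(C)C)(C(C)C)C(C)C)c2cc(CC=C(C)C)ccc12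
F5 | step 4 | 3-iodo-1-(triisopropylsilyl)-5-(triisopropylsilyloxy)indole | CC(C)[Si](C(C)C)(C(C)C)Oc1ccc2c(c1)c(I)cn2[Si](C(C)C)(C(C)C)C(C)C
F6 | step 4 | (4-bromo-2,3,5,6-tetramethoxyphenyl)lithium | [Li]c1c(OC)c(OC)c(Br)c(OC)c1OC
F7 | step 4 | (4-bromo-2,3,5,6-tetramethoxyphenyl)zinc chloride | Cl[Zn]c1c(OC)c(OC)c(Br)c(OC)c1OC
F8 | step 7 | 6-allyl-3-{2,3,5,6-tetramethoxy-4-[1-(triisopropylsilyl)-5-(triisopropylsilyloxy)indol-3-yl]phenyl}-2-(trimethylsilyl)-1H-indole | COc1c(OC)c(-c2cn([Si](C(C)C)(C(C)C)C(C)C)c3ccc(O[Si](C(C)C)(C(C)C)C(C)C)cc23)c(OC)c(OC)c1-c1c([Si](C)(C)C)[nH]c2cc(CC=C)ccc12
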